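Early on, the substrate in the epsilon flask (the asked flask, followed so far) falls fast: at 25.0 s it stands at 39.5% with target at 21.4%, and by 30.0 s an unseen pool holds 37.6% of the charge.

| flask | substrate | partner | remark | time |
|---|---|---|---|---|
| epsilon | 5 mM | 1.1 equiv | the very flask that is asked about, followed so far |  |
| gamma | 2.5 mM | 1.1 equiv | run made earlier |  |
| flask | 5.0 mM | 1.10 equiv |  | 2.0 min |

- epsilon (time / s: target / %, substrate / %): 25.0: 21.4, 39.5; 30.0: 25.9, 36.5
- gamma (time / s: target / %, substrate / %): 30.0: 15.5, 40.0; 40.0: 20.5, 36.5; 50.0: 27.7, 35.5

(each reading ± 1 percentage point)

- the moment within 2.0 min at which there is most target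
- the amount of target, in percent of the substrate charged, at that time

- what was read earlier has a scatter of 1 percentage point, one standard deviation

Turn the amount first. By hand, doubling the charge leaves the percent at a given time unchanged for a first-order step and about doubles it early for a step between two dissolved species. From c(substrate) = 2.5 mM to 5 mM, twice the charge, target at 30.0 s grows by a factor of 1.67, a reading that leans to the second.

Then the time. The last slope of epsilon, held to 2.0 min, would give 107%, beyond the charge, so the rate must fall. The last two epsilon readings give 0.667 for the drain ratio, substrate lost per target gained. Above one the pool fills; below one it feeds target. The crossing already lies behind this flask, though the figure is loose with a scatter of 1 percentage point. This reckoning therefore puts the maximum at the end of the window and gives no amount.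

The forecast says 2 min and 61%: “I expect the maximum at the end of the window”.

The flask gives 2.00 min and 52.9%: the time holds, and the amount is 8.1 points lower.

    partner ⇌ dormant form (K = 0.500, k = 0.250 s⁻¹)
    2 second intermediate → homo product (k = 3.60 M⁻¹ s⁻¹)
    partner → second intermediate (k = 0.130 s⁻¹)
    open intermediate + second intermediate → target (k = 8.70 M⁻¹ s⁻¹)
    substrate ⇌ open intermediate (K = 1.20, k = 0.0980 s⁻¹)

From 1.00 min to 2.00 min the drain ratio in the flask is 0.520, still below one, and over that stretch the open intermediate falls from 31.0% to 25.4%. The gain slows as partner, the limiting reagent, stands at 0.442% of its charge by 1.00 min: a run with partner held up reaches 98.1% against 52.9%, the largest single effect.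

Left until 5.0 min, the same flask loses substrate from 21.7% to 18.3%, and at the early drain ratio that predicts 58.0% target. The computed amount is 59.8%.

The earlier runs and the new flask were generated by integration for an exercise; the scatter is artificial.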